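(The readings are calculated for substances that don't exist; the scatter is artificial.)

When a reaction slows, you suspect first that too little substrate remains or that equilibrium is near. Here is a flask that slows, and what is asked of it.

| flask | G | Q | time |
|---|---|---|---|
| green | 0.100 M | 0.00300 M |  |
| ochre | 0.0600 M | 0.00300 M |  |
| blue | 0.100 M | 0.00450 M |  |
| violet | 0.150 M | 0.00300 M |  |
| red | 0.100 M | 0.00300 M | 20 min |

- green run (time / min: [X] / M): 1.4: 0.0139; 2.7: 0.0184; 4.0: 0.0223; 5.4: 0.0243; 6.8: 0.0258; 8.1: 0.0257
- ochre run (time / min: [X] / M): 1.4: 0.0085; 2.7: 0.0151; 4.0: 0.0173; 5.4: 0.0176; 6.8: 0.0194; 8.1: 0.0200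
- blue run (time / min: [X] / M): 1.4: 0.0196; 2.7: 0.0268; 4.0: 0.0318; 5.4: 0.0327; 6.8: 0.0340; 8.1: 0.0361
- violet run (time / min: [X] / M): 1.4: 0.0130; 2.7: 0.0225; 4.0: 0.0257; 5.4: 0.0288; 6.8: 0.0304; 8.1: 0.0313

(scatter of a reading: 0.001 M)

- Overall: G -> X, with Q as catalyst.
- Constant volume, constant temperature.
- The analysis sees a species whether free or bound.
- An order is taken over about fifteen percent of the charge, up and down.

- order of the initial rate in [G], near the charge of the green run, the rate being that where two percent of its G are X (one fixed amount of X, the same in the runs compared)
- order of the initial rate in [Q], near the charge of the green run, the rate being that where two percent of its G are X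
- X in the red run at 20 min, as a share of the G charged

Two numbers do not seem to go together. The green run levels off, reading 0.0257 M of X at its last time with 0.0743 M of its G not turned to X, which looks like an equilibrium. But the blue run, with the same G charged and more Q, reaches 0.0361 M by the same time, more than green, and a catalyst is not supposed to shift an equilibrium.

So look for what stays nearly constant between these two runs, and freeze it. Divide the last [X] by the [Q] charged:

green: 0.0257 M / 0.00300 M = 8.57

blue: 0.0361 M / 0.00450 M = 8.02

Call this the ration, the X made per Q charged by the last reading at this G charge; its usual name is the turnover number. It belongs to that G charge, since the ochre run gives 6.67 and the violet run 10.4. I read the levelling as Q being lost during the run, an estimate from these ratios.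

The red run has the green charge, and the last two green readings differ by 1.00 × 10⁻⁴ M, less than the scatter of 0.001 M. So I take the ration as reached by 20 min:

share of G = 8.57 × 0.00300 M / 0.100 M = 25.7 %

The forecast gives 27.5 % (25.5 % to 31 %), higher than my figure, with orders 0.45 in [G] and 1 in [Q]. Its ground is the same comparison: “X/Q against time nearly overlays for green and blue”.

The simulation gives 26.5 % for the red run, with orders 0.42 in [G] and 1.1 in [Q], each inside the forecast's range. At equal X made, the blue run goes at 1.5 times the green rate.

    Q + G ⇌ QG, settled at all times (29.60 /M)
    QG ⇌ X + Q (13.02 /min, 37.56 /M/min)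
    Q → Ky (0.6120 /min)
    2 G ⇌ G2, settled at all times (147.0 /M)

The red result, taken as a ration, is 8.83, more than the 8.57 read in the green run at 8.1 min. For the blue run the green ration gives 0.0385 M, against 0.0361 M read at its last time. A quarter of the G charged is 0.0250 M, and X came to it at 6.31 min in the green run but at 2.31 min in the blue run.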